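The target is disconnected at the C7–C8 bond of cyclopentanone ring A (C6–C10: C6 carbinol, C7 CH-isopropyl, C8 methylene, C9 ketone, C10 C-methyl), leaving cycloheptene ring B (C1–C6 plus C10) intact. The key step exploits that C8 is alpha to the C9 ketone while its neighbour C7 bears an isopropyl group. A C8 alpha-keto radical adds 5-exo to a 2-methylpropenyl group on C6, so one operation closes ring A, creates the C7 stereocentre and turns the alkene into isopropyl. The precursor is a fully substituted ring B bromomethyl ketone carrying the C1 anisoate, the C6 silyl ether and the C6 alkenyl group cis to the C10 bromoacetyl arm.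

Key step: step 12

Remark: in step 3 hydride is assumed to approach past the ethynyl group and away from the methyl group; if the opposite face were preferred, the antipodal catalyst would give the same C10 configuration.

Step 1
Reactants: 1 cycloheptane-1,3-dione
Product: 2 2-methylcycloheptane-1,3-dione
Conditions: MeI (1.1 equiv), K2CO3, acetone, reflux
Reagents that add atoms: iodomethane, CI
Why: Enolate C-alkylation at the doubly activated carbon of the cyclic 1,3-diketone should install the future C10 methyl group; no stereocentre is formed.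

Step 2
Reactants: 2 2-methylcycloheptane-1,3-dione
Product: 3 2-ethynyl-2-methylcycloheptane-1,3-dione
Conditions: TMS-EBX (1.3 equiv), TBAF (1.3 equiv), THF, −78 °C to rt
Reagents that add atoms: TMS-EBX, 1-[(trimethylsilyl)ethynyl]-1,2-benziodoxol-3(1H)-one, C[Si](C)(C)C#CI1OC(=O)c2ccccc12
Why: Electrophilic alkynylation of the stabilised tertiary enolate by the ethynylbenziodoxolone set free in the flask should place the ethynyl group (future C9 and C8) between the two carbonyls, giving an achiral dione with a prochiral quaternary carbon.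

Step 3
Reactants: 3 2-ethynyl-2-methylcycloheptane-1,3-dione
Product: 4 (2S,3R)-2-ethynyl-3-hydroxy-2-methylcycloheptan-1-one
Conditions: (S)-2-methyl-CBS-oxazaborolidine (0.2 equiv), catecholborane (1.1 equiv), toluene, −78 °C; then MeOH
Reagents that add atoms: none
Why: Corey–Bakshi–Shibata reduction should reduce one of the two enantiotopic carbonyls (desymmetrisation), the catalyst fixing the carbinol as R and hydride arriving past the slim ethynyl group, so the same event defines C10; the carbinol only marks the future C6 carbonyl and a minor diastereomer would be removed by chromatography.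

Step 4
Reactants: 4 (2S,3R)-2-ethynyl-3-hydroxy-2-methylcycloheptan-1-one
Product: 6 (6R,7S)-7-methyl-6-(trimethylsilyloxy)-7-[(trimethylsilyl)ethynyl]cyclohept-2-en-1-one, via tris-silyl enol ether 5 (not isolated)
Conditions: TMSOTf (4 equiv), Et3N (6 equiv), Zn(OTf)2 (10 mol %), CH2Cl2, 0 °C to rt; then Pd(OAc)2 (1.1 equiv), MeCN, rt
Reagents that add atoms: trimethylsilyl triflate, C[Si](C)(C)OS(=O)(=O)C(F)(F)F
Why: Soft silylation of the hydroxyl, of the ketone toward its only enolisable side (C2) and of the alkyne C–H, followed by Saegusa–Ito dehydrogenation of the silyl enol ether, should give the C2=C3 enone with alcohol and alkyne masked; no stereocentre changes.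

Step 5
Reactants: 6 (6R,7S)-7-methyl-6-(trimethylsilyloxy)-7-[(trimethylsilyl)ethynyl]cyclohept-2-en-1-one
Product: 9 (6R,7S)-6-hydroxy-3,7-dimethyl-7-[(trimethylsilyl)ethynyl]cyclohept-2-en-1-one, via silyl enol ether 7 (not isolated), via O-silyl methyl enone 8 (not isolated)
Conditions: Me2CuLi (from MeLi and CuI), TMSCl, THF, −78 °C; then Pd(OAc)2 (1.1 equiv), MeCN, rt; then 1 M HCl, THF, 0 °C
Reagents that add atoms: lithium dimethylcuprate, [Li+].C[Cu-]C
Why: Cuprate conjugate addition with chlorosilane trapping puts the methyl group on C3, a second Saegusa–Ito oxidation restores the C2=C3 double bond and erases the transient C3 stereocentre, and dilute acid removes only the O-silyl group.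

Step 6
Reactants: 9 (6R,7S)-6-hydroxy-3,7-dimethyl-7-[(trimethylsilyl)ethynyl]cyclohept-2-en-1-one
Product: 10 (2S)-2,5-dimethyl-2-[(trimethylsilyl)ethynyl]cyclohept-4-ene-1,3-dione
Conditions: Dess–Martin periodinane, CH2Cl2, 0 °C to rt
Reagents that add atoms: none
Why: Dess–Martin oxidation of the secondary alcohol should regenerate the C6 carbonyl without touching enone or silylalkyne, leaving C10 as the only stereocentre of an ene-dione whose two carbonyls are now different.

Step 7
Reactants: 10 (2S)-2,5-dimethyl-2-[(trimethylsilyl)ethynyl]cyclohept-4-ene-1,3-dione; 11 2-methylprop-1-enylmagnesium bromide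
Product: 12 (6S,7S)-6-hydroxy-3,7-dimethyl-6-(2-methylprop-1-enyl)-7-[(trimethylsilyl)ethynyl]cyclohept-2-en-1-one
Conditions: 11 (1.2 equiv), THF, −78 °C; sat. aq. NH4Cl at −78 °C
Reagents that add atoms: none
Why: Grignard 1,2-addition should take place at the saturated C6 ketone, which is more electrophilic than the conjugated C1 carbonyl, and from the face flanked by the rod-like alkynyl group and not by the C10 methyl group, setting C6 with the alkenyl group cis to the alkyne arm.

Step 8
Reactants: 12 (6S,7S)-6-hydroxy-3,7-dimethyl-6-(2-methylprop-1-enyl)-7-[(trimethylsilyl)ethynyl]cyclohept-2-en-1-one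
Product: 14 (1S,2R,3R)-2-ethynyl-2,5-dimethyl-1-(2-methylprop-1-enyl)cyclohept-4-ene-1,3-diol, via silylalkyne diol 13 (not isolated)
Conditions: Me4NBH(OAc)3 (5 equiv), MeCN/AcOH 1:1, −30 to 0 °C; then K2CO3, MeOH, rt
Reagents that add atoms: none
Why: Evans–Saksena reduction delivers hydride from boron bound to the C6 hydroxyl, so the C1 hydroxyl forms anti to the C6 oxygen (C1 R), and methanolysis then frees the terminal alkyne at a stage with no carbonyl left for retro-aldol cleavage.

Step 9
Reactants: 14 (1S,2R,3R)-2-ethynyl-2,5-dimethyl-1-(2-methylprop-1-enyl)cyclohept-4-ene-1,3-diol; 15 4-methoxybenzoyl chloride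
Product: 16 (1R,6S,7R)-7-ethynyl-6-hydroxy-3,7-dimethyl-6-(2-methylprop-1-enyl)cyclohept-2-en-1-yl 4-methoxybenzoate
Conditions: 15 (1.5 equiv), Et3N, DMAP (0.2 equiv), CH2Cl2, 0 °C to rt
Reagents that add atoms: none
Why: DMAP-catalysed acylation should esterify only the secondary allylic C1 hydroxyl, the tertiary C6 hydroxyl being too hindered, with retention because no C–O bond is broken.

Step 10
Reactants: 16 (1R,6S,7R)-7-ethynyl-6-hydroxy-3,7-dimethyl-6-(2-methylprop-1-enyl)cyclohept-2-en-1-yl 4-methoxybenzoate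
Product: 18 (1R,6S,7R)-7-acetyl-6-hydroxy-3,7-dimethyl-6-(2-methylprop-1-enyl)cyclohept-2-en-1-yl 4-methoxybenzoate, via vinylsilane 17 (not isolated)
Conditions: [Cp*Ru(MeCN)3]PF6 (5 mol %), (EtO)3SiH (1.3 equiv), CH2Cl2, 0 °C to rt; then KF, KHCO3, 30% H2O2, THF/MeOH, rt
Reagents that add atoms: hydrogen peroxide, OO
Why: Markovnikov hydrosilylation of the terminal alkyne places silicon on C9 and spares the trisubstituted alkenes, and Tamao–Fleming oxidation of the 1,1-disubstituted vinylsilane gives the C9 methyl ketone, a formal hydration that avoids carbophilic Lewis acids, which would cycloisomerise the 1,5-enyne units.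

Step 11
Reactants: 18 (1R,6S,7R)-7-acetyl-6-hydroxy-3,7-dimethyl-6-(2-methylprop-1-enyl)cyclohept-2-en-1-yl 4-methoxybenzoate
Product: 20 (1R,6S,7R)-7-(2-bromoacetyl)-3,7-dimethyl-6-(2-methylprop-1-enyl)-6-(trimethylsilyloxy)cyclohept-2-en-1-yl 4-methoxybenzoate, via bis-silyl enol ether 19 (not isolated)
Conditions: TMSOTf (3 equiv), Et3N (4 equiv), CH2Cl2, −78 to 0 °C; then NBS (1.05 equiv), THF, −78 °C
Reagents that add atoms: trimethylsilyl triflate, C[Si](C)(C)OS(=O)(=O)C(F)(F)F; N-bromosuccinimide, BrN1C(=O)CCC1=O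
Why: Silyl triflate and amine silylate the tertiary C6 hydroxyl and convert the methyl ketone, enolisable only toward C8, into its silyl enol ether, whose bromination by NBS at −78 °C should be far faster than attack on either trisubstituted alkene.

Step 12
Reactants: 20 (1R,6S,7R)-7-(2-bromoacetyl)-3,7-dimethyl-6-(2-methylprop-1-enyl)-6-(trimethylsilyloxy)cyclohept-2-en-1-yl 4-methoxybenzoate
Product: 21 (3R,3aS,8R,8aR)-6,8a-dimethyl-1-oxo-3-(propan-2-yl)-3a-(trimethylsilyloxy)-1,2,3,3a,4,5,8,8a-octahydroazulen-8-yl 4-methoxybenzoate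
Conditions: (Me3Si)3SiH (1.3 equiv), AIBN (0.2 equiv), benzene, 80 °C, syringe-pump addition over 8 h, 5 mM
Reagents that add atoms: none
Why: Bromine abstraction by the silyl radical gives the electrophilic C8 radical alpha to the C9 carbonyl, which adds to C7 of the electron-rich 2-methylpropenyl group, and the tertiary radical so formed takes hydrogen from the silane to become the isopropyl group and pass on the chain. The closest known reaction type is the hydride-mediated cyclisation of alpha-halo ketone radicals onto trisubstituted alkenes. Ring A closes in the 5-exo-trig mode, and because the bromoacetyl arm on C10 and the alkenyl arm on C6 sit on the same face of ring B only the cis-fused bicycle is accessible. The C7 stereocentre is controlled by 1,3-allylic strain: the alkene methyl group cis to C6 forces the smallest C6 substituent, the oxygen, into the alkene plane, so the arm from C10 attacks the face that leaves the isopropyl group cis to the C6 oxygen. The step needs attack at C7 and not at the gem-dimethyl carbon (6-endo, often preferred when the carbonyl lies inside the forming ring) or at C2 of the ring alkene; the unsubstituted acceptor carbon with its tertiary radical outcome secures the first, and the strain of the bridged bicyclo[4.2.1] alternative together with inductive deactivation of the ring alkene by the allylic ester secures the second. Slow addition of the less reactive silane at high dilution should keep hydrogen transfer to C8 slower than ring closure.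

Step 13
Reactants: 21 (3R,3aS,8R,8aR)-6,8a-dimethyl-1-oxo-3-(propan-2-yl)-3a-(trimethylsilyloxy)-1,2,3,3a,4,5,8,8a-octahydroazulen-8-yl 4-methoxybenzoate
Product: 22 (3R,3aS,8R,8aR)-3a-hydroxy-6,8a-dimethyl-1-oxo-3-(propan-2-yl)-1,2,3,3a,4,5,8,8a-octahydroazulen-8-yl 4-methoxybenzoate
Conditions: AcOH/THF/H2O 3:1:1, rt
Reagents that add atoms: none
Why: Mild acid hydrolysis of the tertiary trimethylsilyl ether should leave the allylic ester intact, and the beta-hydroxy ketone cannot dehydrate because C10 bears no hydrogen; no stereocentre is touched.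

Compound list
1 | cycloheptane-1,3-dione | O=C1CCCCC(=O)C1 | starting material
2 | 2-methylcycloheptane-1,3-dione | CC1C(=O)CCCCC1=O | intermediate
3 | 2-ethynyl-2-methylcycloheptane-1,3-dione | C#CC1(C)C(=O)CCCCC1=O | intermediate
4 | (2S,3R)-2-ethynyl-3-hydroxy-2-methylcycloheptan-1-one | O=C1CCCC[C@@H](O)[C@]1(C)C#C | intermediate
5 | (6R,7S)-7-methyl-1,6-bis(trimethylsilyloxy)-7-[(trimethylsilyl)ethynyl]cyclohept-1-ene | C[Si](C)(C)OC1=CCCC[C@@H](O[Si](C)(C)C)[C@]1(C)C#C[Si](C)(C)C | intermediate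
6 | (6R,7S)-7-methyl-6-(trimethylsilyloxy)-7-[(trimethylsilyl)ethynyl]cyclohept-2-en-1-one | O=C1C=CCC[C@@H](O[Si](C)(C)C)[C@]1(C)C#C[Si](C)(C)C | intermediate
7 | (6R,7S)-3,7-dimethyl-1,6-bis(trimethylsilyloxy)-7-[(trimethylsilyl)ethynyl]cyclohept-1-ene (both C3 epimers) | C[Si](C)(C)OC1=CC(C)CC[C@@H](O[Si](C)(C)C)[C@]1(C)C#C[Si](C)(C)C | intermediate
8 | (6R,7S)-3,7-dimethyl-6-(trimethylsilyloxy)-7-[(trimethylsilyl)ethynyl]cyclohept-2-en-1-one | O=C1C=C(C)CC[C@@H](O[Si](C)(C)C)[C@]1(C)C#C[Si](C)(C)C | intermediate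
9 | (6R,7S)-6-hydroxy-3,7-dimethyl-7-[(trimethylsilyl)ethynyl]cyclohept-2-en-1-one | O=C1C=C(C)CC[C@@H](O)[C@]1(C)C#C[Si](C)(C)C | intermediate
10 | (2S)-2,5-dimethyl-2-[(trimethylsilyl)ethynyl]cyclohept-4-ene-1,3-dione | O=C1C=C(C)CCC(=O)[C@]1(C)C#C[Si](C)(C)C | intermediate
11 | 2-methylprop-1-enylmagnesium bromide | CC(C)=C[Mg]Br | starting material
12 | (6S,7S)-6-hydroxy-3,7-dimethyl-6-(2-methylprop-1-enyl)-7-[(trimethylsilyl)ethynyl]cyclohept-2-en-1-one | O=C1C=C(C)CC[C@](O)(C=C(C)C)[C@]1(C)C#C[Si](C)(C)C | intermediate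
13 | (1S,2R,3R)-2,5-dimethyl-1-(2-methylprop-1-enyl)-2-[(trimethylsilyl)ethynyl]cyclohept-4-ene-1,3-diol | O[C@@H]1C=C(C)CC[C@](O)(C=C(C)C)[C@]1(C)C#C[Si](C)(C)C | intermediate
14 | (1S,2R,3R)-2-ethynyl-2,5-dimethyl-1-(2-methylprop-1-enyl)cyclohept-4-ene-1,3-diol | O[C@@H]1C=C(C)CC[C@](O)(C=C(C)C)[C@]1(C)C#C | intermediate
15 | 4-methoxybenzoyl chloride | COc1ccc(cc1)C(Cl)=O | starting material
16 | (1R,6S,7R)-7-ethynyl-6-hydroxy-3,7-dimethyl-6-(2-methylprop-1-enyl)cyclohept-2-en-1-yl 4-methoxybenzoate | COc1ccc(cc1)C(=O)O[C@@H]1C=C(C)CC[C@](O)(C=C(C)C)[C@]1(C)C#C | intermediate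
17 | (1R,6S,7R)-6-hydroxy-3,7-dimethyl-6-(2-methylprop-1-enyl)-7-[1-(triethoxysilyl)ethenyl]cyclohept-2-en-1-yl 4-methoxybenzoate | COc1ccc(cc1)C(=O)O[C@@H]1C=C(C)CC[C@](O)(C=C(C)C)[C@]1(C)C(=C)[Si](OCC)(OCC)OCC | intermediate
18 | (1R,6S,7R)-7-acetyl-6-hydroxy-3,7-dimethyl-6-(2-methylprop-1-enyl)cyclohept-2-en-1-yl 4-methoxybenzoate | COc1ccc(cc1)C(=O)O[C@@H]1C=C(C)CC[C@](O)(C=C(C)C)[C@]1(C)C(C)=O | intermediate
19 | (1R,6S,7S)-3,7-dimethyl-6-(2-methylprop-1-enyl)-6-(trimethylsilyloxy)-7-[1-(trimethylsilyloxy)ethenyl]cyclohept-2-en-1-yl 4-methoxybenzoate | COc1ccc(cc1)C(=O)O[C@@H]1C=C(C)CC[C@](O[Si](C)(C)C)(C=C(C)C)[C@]1(C)C(=C)O[Si](C)(C)C | intermediate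
20 | (1R,6S,7R)-7-(2-bromoacetyl)-3,7-dimethyl-6-(2-methylprop-1-enyl)-6-(trimethylsilyloxy)cyclohept-2-en-1-yl 4-methoxybenzoate | COc1ccc(cc1)C(=O)O[C@@H]1C=C(C)CC[C@](O[Si](C)(C)C)(C=C(C)C)[C@]1(C)C(=O)CBr | intermediate
21 | (3R,3aS,8R,8aR)-6,8a-dimethyl-1-oxo-3-(propan-2-yl)-3a-(trimethylsilyloxy)-1,2,3,3a,4,5,8,8a-octahydroazulen-8-yl 4-methoxybenzoate | COc1ccc(C(=O)O[C@@H]2C=C(C)CC[C@]3(O[Si](C)(C)C)[C@@H](C(C)C)CC(=O)[C@]23C)cc1 | intermediate
22 | (3R,3aS,8R,8aR)-3a-hydroxy-6,8a-dimethyl-1-oxo-3-(propan-2-yl)-1,2,3,3a,4,5,8,8a-octahydroazulen-8-yl 4-methoxybenzoate | COc1ccc(C(=O)O[C@@H]2C=C(C)CC[C@]3(O)[C@@H](C(C)C)CC(=O)[C@]23C)cc1 | target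

Total step count: 13. Longest linear sequence: 13 steps, from cycloheptane-1,3-dione to 22.

Steps most likely to fail

Step 12. What may go wrong:
- hydrogen transfer to the C8 radical before ring closure, since a carbonyl inside the forming ring slows 5-exo closure;
- closure onto C2 of the ring alkene;
- attack on the wrong alkene face at C7;
- 1,5-hydrogen transfer from C1–H to the tertiary radical.

Fallback, from 19 back to 21: the ring is closed by an organopalladium route and not by a radical one. Pd(OAc)2 in MeCN should turn the silyl enol ether 19 into a palladium enolate that inserts the 2-methylpropenyl alkene 5-exo (cycloalkenylation of the Saegusa–Ito type) and loses hydride from a methyl group. This gives the isopropenyl ketone (3R,3aS,8R,8aR)-6,8a-dimethyl-1-oxo-3-(prop-1-en-2-yl)-3a-(trimethylsilyloxy)-1,2,3,3a,4,5,8,8a-octahydroazulen-8-yl 4-methoxybenzoate F1. Hydrogenation of its 1,1-disubstituted alkene with RhCl(PPh3)3 and H2, which should spare the trisubstituted ring alkene, gives 21.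

Step 7. What may go wrong:
- addition from the methyl-flanked face of the C6 carbonyl;
- competing addition at the C1 carbonyl;
- retro-aldol fragmentation of the congested magnesium aldolate.

Fallback, from 3 back to 12: the order of events is inverted so that the alkenyl group is added while only one carbonyl is present.
- Reduction of 3 with the (R)-catalyst and catecholborane gives the enantiomeric hydroxy ketone (2R,3S)-2-ethynyl-3-hydroxy-2-methylcycloheptan-1-one F2, whose remaining carbonyl is now the future C6.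
- Compound 11 (2.5 equiv, THF, −78 °C) should add to its magnesium alkoxide from the alkyne face, the methyl face being further shielded by the cis alkoxide, to give (1S,2R,3S)-2-ethynyl-2-methyl-1-(2-methylprop-1-enyl)cycloheptane-1,3-diol F3.
- Dess–Martin oxidation of the secondary hydroxyl gives (2S,3S)-2-ethynyl-3-hydroxy-2-methyl-3-(2-methylprop-1-enyl)cycloheptan-1-one F4.
- Silylation as in step 4 gives (6S,7R)-7-methyl-6-(2-methylprop-1-enyl)-1,6-bis(trimethylsilyloxy)-7-[(trimethylsilyl)ethynyl]cyclohept-1-ene F5, and Pd(OAc)2 converts it into (6S,7S)-7-methyl-6-(2-methylprop-1-enyl)-6-(trimethylsilyloxy)-7-[(trimethylsilyl)ethynyl]cyclohept-2-en-1-one F6.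
- Me2CuLi with TMSCl gives (6S,7R)-3,7-dimethyl-6-(2-methylprop-1-enyl)-1,6-bis(trimethylsilyloxy)-7-[(trimethylsilyl)ethynyl]cyclohept-1-ene F7, and Pd(OAc)2 gives (6S,7S)-3,7-dimethyl-6-(2-methylprop-1-enyl)-6-(trimethylsilyloxy)-7-[(trimethylsilyl)ethynyl]cyclohept-2-en-1-one F8.
- HF·pyridine buffered with pyridine removes the O-silyl group to give 12.

Step 10. What may go wrong:
- silicon delivered to the terminal carbon C8 at this neopentyl alkyne;
- ester cleavage or retro-aldol ring opening during the basic peroxide oxidation.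

Fallback, from 16 back to 18: the alkyne is oxidised by way of the alkene. Semi-hydrogenation with H2 over Pd on CaCO3 poisoned with Pb(OAc)2, with quinoline, gives (1R,6S,7R)-7-ethenyl-6-hydroxy-3,7-dimethyl-6-(2-methylprop-1-enyl)cyclohept-2-en-1-yl 4-methoxybenzoate F9. Tsuji–Wacker oxidation (PdCl2, CuCl, O2, DMF/H2O) of its only monosubstituted alkene gives 18.

Further compounds
F1 | step 12 | (3R,3aS,8R,8aR)-6,8a-dimethyl-1-oxo-3-(prop-1-en-2-yl)-3a-(trimethylsilyloxy)-1,2,3,3a,4,5,8,8a-octahydroazulen-8-yl 4-methoxybenzoate | COc1ccc(C(=O)O[C@@H]2C=C(C)CC[C@]3(O[Si](C)(C)C)[C@@H](C(C)=C)CC(=O)[C@]23C)cc1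
F2 | step 7 | (2R,3S)-2-ethynyl-3-hydroxy-2-methylcycloheptan-1-one | O=C1CCCC[C@H](O)[C@@]1(C)C#C
F3 | step 7 | (1S,2R,3S)-2-ethynyl-2-methyl-1-(2-methylprop-1-enyl)cycloheptane-1,3-diol | O[C@H]1CCCC[C@](O)(C=C(C)C)[C@]1(C)C#C
F4 | step 7 | (2S,3S)-2-ethynyl-3-hydroxy-2-methyl-3-(2-methylprop-1-enyl)cycloheptan-1-one | O=C1CCCC[C@](O)(C=C(C)C)[C@]1(C)C#C
F5 | step 7 | (6S,7R)-7-methyl-6-(2-methylprop-1-enyl)-1,6-bis(trimethylsilyloxy)-7-[(trimethylsilyl)ethynyl]cyclohept-1-ene | C[Si](C)(C)OC1=CCCC[C@](O[Si](C)(C)C)(C=C(C)C)[C@]1(C)C#C[Si](C)(C)C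
F6 | step 7 | (6S,7S)-7-methyl-6-(2-methylprop-1-enyl)-6-(trimethylsilyloxy)-7-[(trimethylsilyl)ethynyl]cyclohept-2-en-1-one | O=C1C=CCC[C@](O[Si](C)(C)C)(C=C(C)C)[C@]1(C)C#C[Si](C)(C)C
F7 | step 7 | (6S,7R)-3,7-dimethyl-6-(2-methylprop-1-enyl)-1,6-bis(trimethylsilyloxy)-7-[(trimethylsilyl)ethynyl]cyclohept-1-ene (both C3 epimers) | C[Si](C)(C)OC1=CC(C)CC[C@](O[Si](C)(C)C)(C=C(C)C)[C@]1(C)C#C[Si](C)(C)C
F8 | step 7 | (6S,7S)-3,7-dimethyl-6-(2-methylprop-1-enyl)-6-(trimethylsilyloxy)-7-[(trimethylsilyl)ethynyl]cyclohept-2-en-1-one | O=C1C=C(C)CC[C@](O[Si](C)(C)C)(C=C(C)C)[C@]1(C)C#C[Si](C)(C)C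
F9 | step 10 | (1R,6S,7R)-7-ethenyl-6-hydroxy-3,7-dimethyl-6-(2-methylprop-1-enyl)cyclohept-2-en-1-yl 4-methoxybenzoate | COc1ccc(cc1)C(=O)O[C@@H]1C=C(C)CC[C@](O)(C=C(C)C)[C@]1(C)C=C
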